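**Retrosynthetic overview**
1. Cut the two C–OMe bonds and both indole C3–quinone bonds: all four substituents trace back to the four equivalent C–Br bonds of one fourfold-symmetric tetrahaloquinone, so the quinone ring is bought, not built.
2. Side chain: 7-bromoindole 1 + prenylstannane 2 → 7-prenylindole 3 (Stille coupling).
3. Key step: bromanil 4 + parent indole 5 → mono-indolyl tribromoquinone 6; one substitution breaks the symmetry, and the donor it installs directs every later substitution.
4. 6 + 3 → para bis-indolyl dibromoquinone 7 (in the flask) → two bromide-to-methoxide exchanges → 8.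
5. Ring order: no ring is formed; both indole bicycles and the six-membered quinone ring are purchased, with no protecting groups and no redox adjustments.

Assumption: 8 has no stereocentre and no stereogenic double bond, so it is one achiral compound and no stereocontrol is needed.

**Route**

Step 1
Reactants: 1 7-bromo-1H-indole; 2 tributyl(3-methylbut-2-en-1-yl)stannane
Product: 3 7-(3-methylbut-2-en-1-yl)-1H-indole
Conditions: Pd(PPh3)4 (5 mol %), 2 (1.3 equiv), DMF, 100 °C
Reagents that add atoms: none
Why: Stille cross-coupling, in which zerovalent palladium inserts into the C7–Br bond, the allyl group is transferred from tin and reductive elimination at the unsubstituted allyl terminus gives the linear prenyl arene, while the neutral conditions leave the free N–H untouched; no stereocentre is formed.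

Step 2
Reactants: 4 2,3,5,6-tetrabromo-1,4-benzoquinone (bromanil); 5 1H-indole
Product: 6 2,3,5-tribromo-6-(1H-indol-3-yl)-1,4-benzoquinone
Conditions: 4 (1.5 equiv), Cs2CO3 (1.1 equiv), MeCN, 0 °C → rt, dark
Reagents that add atoms: none
Why: Nucleophilic vinylic substitution (addition–elimination) on a haloquinone, in which the enamine-like C3 of neutral indole adds to one of the four equivalent C–Br carbons (each the β-carbon of an enone), bromide is expelled and Cs2CO3 takes up HBr, and the new indolyl group acts as a vinylogous amide donor that lowers the electrophilicity enough for the reaction to stop after one substitution when 4 is in excess; no stereocentre is formed.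

Step 3
Reactants: 6 2,3,5-tribromo-6-(1H-indol-3-yl)-1,4-benzoquinone; 3 7-(3-methylbut-2-en-1-yl)-1H-indole
Product: 8 2,5-dimethoxy-3-(1H-indol-3-yl)-6-[7-(3-methylbut-2-en-1-yl)-1H-indol-3-yl]-1,4-benzoquinone, via dibromo bis-indolylquinone 7 (not isolated)
Conditions: 3 (1.5 equiv), Cs2CO3 (1.5 equiv), MeCN, rt → 45 °C; then evaporate, NaOMe (8 equiv), MeOH–THF, 55 °C; aq NH4Cl
Reagents that add atoms: sodium methoxide, [Na+].[O-]C
Why: A second addition–elimination on the haloquinone followed by double methanolysis of the vinylogous acyl bromides, in which 3 attacks the C–Br carbon that is β to the carbonyl not conjugated to the first indole and para to it (attack next to the first indole would break its push–pull conjugation), giving the 2,5-diaryl pattern of 7, and methoxide then replaces the two remaining bromides, each still β to a carbonyl, after which further methoxide attack is degenerate; no stereocentre is formed.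

**Compound list**
1 | 7-bromo-1H-indole | Brc1cccc2cc[nH]c12 | starting material
2 | tributyl(3-methylbut-2-en-1-yl)stannane | CCCC[Sn](CCCC)(CCCC)CC=C(C)C | starting material
3 | 7-(3-methylbut-2-en-1-yl)-1H-indole | CC(C)=CCc1cccc2cc[nH]c12 | intermediate
4 | 2,3,5,6-tetrabromo-1,4-benzoquinone (bromanil) | O=C1C(Br)=C(Br)C(=O)C(Br)=C1Br | starting material
5 | 1H-indole | c1ccc2[nH]ccc2c1 | starting material
6 | 2,3,5-tribromo-6-(1H-indol-3-yl)-1,4-benzoquinone | O=C1C(Br)=C(Br)C(=O)C(c2c[nH]c3ccccc23)=C1Br | intermediate
7 | 2,5-dibromo-3-(1H-indol-3-yl)-6-[7-(3-methylbut-2-en-1-yl)-1H-indol-3-yl]-1,4-benzoquinone | O=C1C(Br)=C(c2c[nH]c3ccccc23)C(=O)C(Br)=C1c1c[nH]c2c(CC=C(C)C)cccc12 | intermediate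
8 | 2,5-dimethoxy-3-(1H-indol-3-yl)-6-[7-(3-methylbut-2-en-1-yl)-1H-indol-3-yl]-1,4-benzoquinone | COC1=C(c2c[nH]c3ccccc23)C(=O)C(OC)=C(c2c[nH]c3c(CC=C(C)C)cccc23)C1=O | target

**Totals and risks**

Total step count: 3. Longest linear sequence: 2 steps (1 → 3 → 8, or 4 → 6 → 8).

Steps most likely to fail, most risky first:

1. Step 3. The quinone 6 is deactivated by its indolyl donor and may react too slowly with 3, so that little 7 reaches the methoxide stage. The fallback sets out from 3 and comes back to the route at 7, and it reverses the order of assembly. Here 3 is the nucleophile that breaks the symmetry of 4 (Cs2CO3, MeCN, 0 °C → rt) and gives 2,3,5-tribromo-6-[7-(3-methylbut-2-en-1-yl)-1H-indol-3-yl]-1,4-benzoquinone F1, which is isolated. F1 is then treated with a large excess of cheap 5 (Cs2CO3, MeCN, 45 °C) to force the slow para substitution and give 7. Compound 7 is purified and taken through the NaOMe stage of step 3 to 8.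

2. Step 2. Attack through nitrogen, double substitution or oxidation of indole by the strongly electron-poor 4 may erode the mono-adduct. The fallback sets out from 5 and comes back to the route at 8. It replaces substitution on a tetrahaloquinone by acid-promoted conjugate addition and re-oxidation on purchased 2,5-dichloro-1,4-benzoquinone. Indole 5 adds to a free C–H position (HCl, THF, rt) to give 2,5-dichloro-3-(1H-indol-3-yl)benzene-1,4-diol F2, which is oxidised in the same flask with DDQ to 2,5-dichloro-3-(1H-indol-3-yl)-1,4-benzoquinone F3. Compound 3 then adds to the one remaining C–H position (AcOH, rt) to give 2,5-dichloro-3-(1H-indol-3-yl)-6-[7-(3-methylbut-2-en-1-yl)-1H-indol-3-yl]benzene-1,4-diol F4, and DDQ converts it into 2,5-dichloro-3-(1H-indol-3-yl)-6-[7-(3-methylbut-2-en-1-yl)-1H-indol-3-yl]-1,4-benzoquinone F5. NaOMe in MeOH–THF at 55 °C exchanges both chlorides of F5 and gives 8.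

3. Step 1. Prenyl transfer from tin can deliver some of the branched 1,1-dimethylallyl isomer, which is hard to separate. The fallback sets out from 1 and comes back to the route at 3, and it builds the prenyl terminus by olefin metathesis instead of transferring it intact. Stille coupling of 1 with allyltributylstannane (Pd(PPh3)4, DMF, 100 °C), which has no regiochemical ambiguity, gives 7-allyl-1H-indole F6. Cross-metathesis of F6 with excess 2-methylbut-2-ene (second-generation Grubbs catalyst, CH2Cl2, 40 °C) gives 3.

**Further compounds**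
F1 | step 3 | 2,3,5-tribromo-6-[7-(3-methylbut-2-en-1-yl)-1H-indol-3-yl]-1,4-benzoquinone | O=C1C(Br)=C(Br)C(=O)C(c2c[nH]c3c(CC=C(C)C)cccc23)=C1Br
F2 | step 2 | 2,5-dichloro-3-(1H-indol-3-yl)benzene-1,4-diol | Oc1cc(Cl)c(O)c(-c2c[nH]c3ccccc23)c1Cl
F3 | step 2 | 2,5-dichloro-3-(1H-indol-3-yl)-1,4-benzoquinone | O=C1C=C(Cl)C(=O)C(c2c[nH]c3ccccc23)=C1Cl
F4 | step 2 | 2,5-dichloro-3-(1H-indol-3-yl)-6-[7-(3-methylbut-2-en-1-yl)-1H-indol-3-yl]benzene-1,4-diol | Oc1c(Cl)c(-c2c[nH]c3ccccc23)c(O)c(Cl)c1-c1c[nH]c2c(CC=C(C)C)cccc12
F5 | step 2 | 2,5-dichloro-3-(1H-indol-3-yl)-6-[7-(3-methylbut-2-en-1-yl)-1H-indol-3-yl]-1,4-benzoquinone | O=C1C(Cl)=C(c2c[nH]c3ccccc23)C(=O)C(Cl)=C1c1c[nH]c2c(CC=C(C)C)cccc12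
F6 | step 1 | 7-allyl-1H-indole | C=CCc1cccc2cc[nH]c12
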